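With the ring numbered C1 (CHOAc), C2, C3 (CHBr), C4 (CMe2), C5=C6 and the side chain C7–C8, the route rests on cutting C1–C2 and C3–C4. C1–O and C3–Br are 1,3-related across C2, flanked by the alkene and the quaternary C4, which is what a vinyl ether leaves on adding across a 2-pyrone. One copper-catalysed asymmetric inverse-demand [4+2] reaction of methyl 5-bromo-2-pyrone-3-carboxylate with 4-methoxybenzyl vinyl ether closes the carbocycle as a lactone-bridged bicyclo[2.2.2]octene, sets C1 and places the C3 oxygen trans to it for invertive bromination. The pyrone bromine marks C6 for side-chain coupling, the two carboxyl carbons become the C4 methyls, and the p-methoxybenzyl ether, unlike a benzyl ether, is removable oxidatively beside alkene and bromide.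

Key step: step 3

Remarks. Locants C1–C8 in the Why lines are those of the target; compound names carry their own systematic locants. The ligand, 2,2′-(propane-2,2-diyl)bis(4-tert-butyl-4,5-dihydro-1,3-oxazole), is used as whichever enantiomer furnishes the (1R,4R,5R) adduct. Compound 5 is made in one step because its commercial supply is uncertain; 1, 3, 4 and 14 are commercial.

Step 1
Reactants: 1 methyl 2-oxo-2H-pyran-3-carboxylate
Product: 2 methyl 5-bromo-2-oxo-2H-pyran-3-carboxylate
Conditions: Br2, NaOAc, AcOH, 50 °C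
Reagents that add atoms: bromine, BrBr
Why: Electrophilic substitution of the 2-pyrone: the ester blocks C3, so bromine attacks C5, the β-carbon of the ring enol ether, and the C6 oxocarbenium ion loses the C5 proton to restore the pyrone.

Step 2
Reactants: 3 4-methoxybenzyl alcohol; 4 vinyl acetate
Product: 5 4-methoxybenzyl vinyl ether (1-methoxy-4-[(vinyloxy)methyl]benzene)
Conditions: [Ir(cod)Cl]2 (1 mol %), Na2CO3, toluene, 100 °C
Reagents that add atoms: none
Why: Iridium-catalysed transfer vinylation of an alcohol by vinyl acetate, driven by capture of the liberated acetic acid by carbonate; no stereocentre is involved.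

Step 3
Reactants: 2 methyl 5-bromo-2-oxo-2H-pyran-3-carboxylate; 5 4-methoxybenzyl vinyl ether
Product: 6 methyl (1R,4R,5R)-7-bromo-5-[(4-methoxybenzyl)oxy]-3-oxo-2-oxabicyclo[2.2.2]oct-7-ene-4-carboxylate (ether group endo, anti to the lactone bridge)
Conditions: Cu(OTf)2 (10 mol %), t-Bu-BOX (11 mol %, its enantiomer chosen for (1R,4R,5R)-6), 4 Å MS, CH2Cl2, −40 °C
Reagents that add atoms: none
Why: The copper–bis(oxazoline) Lewis acid chelates the ester and lactone carbonyls of 2 and lowers the diene LUMO, and the vinyl ether adds in an asynchronous concerted inverse-electron-demand Diels–Alder reaction, its CH2 terminus bonding to pyrone C6 (the C1–C2 bond) and its oxygenated carbon to pyrone C3 (the C3–C4 bond). The closest known reaction type is the chiral Lewis acid-catalysed [4+2] cycloaddition of 3-carbomethoxy-2-pyrone with vinyl ethers, from which 2 differs only by the 5-bromo substituent, which makes the diene more electron-poor. The carbocycle closes by intermolecular [4+2] cycloaddition, the lactone staying as the two-atom bridge of a 2-oxabicyclo[2.2.2]octene. C1 and the quaternary bridgehead are set by the face of the chelated pyrone that the tert-butyl groups of the ligand leave open, and the ether carbon (C3) by the endo approach of the alkoxy group, which places it anti to the lactone bridge and so trans to the C1 oxygen. The step needs regio-, endo and facial selectivity: the polarised diene (electrophilic C6) against the nucleophilic CH2 of the vinyl ether secures the first, secondary orbital and electrostatic attraction in the endo transition state the second, and two-point binding to the chiral divalent copper centre the third. Low temperature keeps the adduct from extruding CO2 and the vinyl ether from cationic polymerisation.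

Step 4
Reactants: 6 the bicyclic lactone
Product: 7 dimethyl (4R,6R)-3-bromo-4-hydroxy-6-[(4-methoxybenzyl)oxy]cyclohex-2-ene-1,1-dicarboxylate
Conditions: NaOMe (0.2 equiv), MeOH, −20 to 0 °C; AcOH quench
Reagents that add atoms: methanol, CO
Why: Base-catalysed lactone methanolysis (transesterification) opens the strained bridge by acyl–oxygen cleavage, so C1 keeps its configuration, and the gem-diester has no α-hydrogen, so neither epimerisation nor β-elimination of the C3 ether can occur.

Step 5
Reactants: 7 the hydroxy diester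
Product: 8 dimethyl (4R,6R)-3-bromo-4-[(tert-butyldimethylsilyl)oxy]-6-[(4-methoxybenzyl)oxy]cyclohex-2-ene-1,1-dicarboxylate
Conditions: TBSCl, imidazole, DMF, rt
Reagents that add atoms: tert-butyldimethylsilyl chloride, CC(C)(C)[Si](C)(C)Cl
Why: Imidazole-promoted silylation of the secondary allylic alcohol masks C1–OH for the hydride and sulfonylation steps, which would otherwise sulfonylate it or let its alkoxide cyclise onto a sulfonate.

Step 6
Reactants: 8 the silyl ether diester
Product: 9 [(4R,6R)-3-bromo-4-[(tert-butyldimethylsilyl)oxy]-6-[(4-methoxybenzyl)oxy]cyclohex-2-ene-1,1-diyl]dimethanol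
Conditions: LiAlH4, THF, 0 °C
Reagents that add atoms: none
Why: Hydride reduction of both esters of a 2,2-disubstituted malonate to the 1,3-diol; the alkenyl bromide, silyl ether and p-methoxybenzyl ether are inert to LiAlH4 at 0 °C.

Step 7
Reactants: 9 the diol
Product: 10 [(4R,6R)-3-bromo-4-[(tert-butyldimethylsilyl)oxy]-6-[(4-methoxybenzyl)oxy]cyclohex-2-ene-1,1-diyl]bis(methylene) dimethanesulfonate
Conditions: MsCl, Et3N, CH2Cl2, 0 °C
Reagents that add atoms: methanesulfonyl chloride, CS(=O)(=O)Cl
Why: Mesylation through sulfene is little slowed by the neopentyl environment, and the two primary hydroxyls are the only free ones.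

Step 8
Reactants: 10 the bis-mesylate
Product: 11 {[(1R,5R)-2-bromo-5-[(4-methoxybenzyl)oxy]-4,4-dimethylcyclohex-2-en-1-yl]oxy}(tert-butyl)dimethylsilane
Conditions: LiEt3BH (excess), THF, 0 °C to reflux; NaOH, H2O2 work-up
Reagents that add atoms: none
Why: SN2 displacement of primary sulfonates by the strongly nucleophilic hydride of LiEt3BH, the usual last stage of a malonate-to-gem-dimethyl conversion; the alkenyl bromide and both ethers do not react.

Step 9
Reactants: 11 the p-methoxybenzyl ether
Product: 12 (1R,5R)-4-bromo-5-[(tert-butyldimethylsilyl)oxy]-2,2-dimethylcyclohex-3-en-1-ol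
Conditions: DDQ, CH2Cl2/pH 7 buffer, 0 °C to rt
Reagents that add atoms: none
Why: Oxidative cleavage of the p-methoxybenzyl ether by DDQ (benzylic hydride abstraction, then hydrolysis of the oxocarbenium ion) leaves the silyl ether, alkene and alkenyl bromide untouched.

Step 10
Reactants: 12 the C3 alcohol
Product: 13 {[(1R,5S)-2,5-dibromo-4,4-dimethylcyclohex-2-en-1-yl]oxy}(tert-butyl)dimethylsilane
Conditions: CBr4, P(n-Oct)3, pyridine, toluene, 70 °C
Reagents that add atoms: tetrabromomethane, BrC(Br)(Br)Br
Why: Appel bromination: bromide displaces the alkoxyphosphonium ion by SN2 with inversion, turning the (R)-alcohol trans to the C1 oxygen into the (S)-bromide cis to it, and it is placed on this robust intermediate because the neopentyl carbinol needs heating.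

Step 11
Reactants: 13 the dibromide; 14 tributyl(1-ethoxyvinyl)stannane
Product: 15 {[(1R,5S)-5-bromo-2-(1-ethoxyvinyl)-4,4-dimethylcyclohex-2-en-1-yl]oxy}(tert-butyl)dimethylsilane
Conditions: Pd(PPh3)4 (5 mol %), toluene, 100 °C; aqueous KF work-up
Reagents that add atoms: none
Why: Stille coupling of the alkenyl bromide with an α-alkoxyvinylstannane as acyl equivalent; zerovalent palladium inserts only into the C(sp2)–Br bond, the hindered secondary C3–Br bond and the allylic silyl ether being inert.

Step 12
Reactants: 15 the ethoxy diene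
Product: 16 1-[(4S,6R)-4-bromo-6-[(tert-butyldimethylsilyl)oxy]-3,3-dimethylcyclohex-1-en-1-yl]-2-chloroethan-1-one
Conditions: NCS, NaHCO3, THF/H2O, 0 °C
Reagents that add atoms: N-chlorosuccinimide, O=C1CCC(=O)N1Cl; water, O
Why: Electrophilic chlorination of the enol ether at its terminal carbon (C8) and hydrolysis of the oxocarbenium ion give the chloromethyl ketone directly, the enol ether being far more nucleophilic than the ring alkene.

Step 13
Reactants: 16 the chloromethyl enone
Product: 17 (1R)-1-[(4S,6R)-4-bromo-6-[(tert-butyldimethylsilyl)oxy]-3,3-dimethylcyclohex-1-en-1-yl]-2-chloroethan-1-ol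
Conditions: (R)-Me-CBS oxazaborolidine (20 mol %), BH3·SMe2, THF, −20 °C
Reagents that add atoms: none
Why: Corey–Bakshi–Shibata reduction: the α-branched cyclohexenyl group acts as the large and CH2Cl as the small substituent, so the (R)-catalyst delivers hydride in the 1,2-mode to the face that gives the (7R)-chlorohydrin under reagent control.

Step 14
Reactants: 17 the chlorohydrin
Product: 18 {[(1R,5S)-5-bromo-2-[(1S)-1-bromo-2-chloroethyl]-4,4-dimethylcyclohex-2-en-1-yl]oxy}(tert-butyl)dimethylsilane
Conditions: CBr4, PPh3, CH2Cl2, −20 to 0 °C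
Reagents that add atoms: tetrabromomethane, BrC(Br)(Br)Br
Why: Appel reaction of the secondary allylic alcohol with SN2 inversion to the (7S)-bromide; attack at the transposed terminus C5 is blocked by the quaternary C4 and ionisation is disfavoured by the β-chlorine.

Step 15
Reactants: 18 the silyl ether
Product: 19 (1R,5S)-5-bromo-2-[(1S)-1-bromo-2-chloroethyl]-4,4-dimethylcyclohex-2-en-1-ol
Conditions: HF·pyridine, pyridine, THF, 0 °C to rt
Reagents that add atoms: none
Why: Fluoride-driven cleavage of the silyl ether under buffered, non-basic and weakly nucleophilic conditions, so the alkyl bromides and the chloride should be neither displaced nor eliminated.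

Step 16
Reactants: 19 the allylic alcohol
Product: 20 (1R,5S)-5-bromo-2-[(1S)-1-bromo-2-chloroethyl]-4,4-dimethylcyclohex-2-en-1-yl acetate (target)
Conditions: Ac2O, Et3N, DMAP (5 mol %), CH2Cl2, 0 °C
Reagents that add atoms: acetic anhydride, CC(=O)OC(C)=O
Why: DMAP-catalysed acylation at oxygen with retention at C1, run cold and briefly so that the amines do not attack the allylic bromide.

Compound list
1 | methyl 2-oxo-2H-pyran-3-carboxylate | COC(=O)C1=CC=COC1=O | starting material
2 | methyl 5-bromo-2-oxo-2H-pyran-3-carboxylate | COC(=O)C1=CC(Br)=COC1=O | intermediate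
3 | 4-methoxybenzyl alcohol | COc1ccc(CO)cc1 | starting material
4 | vinyl acetate | CC(=O)OC=C | starting material
5 | 4-methoxybenzyl vinyl ether | C=COCc1ccc(OC)cc1 | intermediate
6 | methyl (1R,4R,5R)-7-bromo-5-[(4-methoxybenzyl)oxy]-3-oxo-2-oxabicyclo[2.2.2]oct-7-ene-4-carboxylate | O=C1O[C@@H]2C[C@@H](OCc3ccc(OC)cc3)[C@@]1(C(=O)OC)C=C2Br | intermediate
7 | dimethyl (4R,6R)-3-bromo-4-hydroxy-6-[(4-methoxybenzyl)oxy]cyclohex-2-ene-1,1-dicarboxylate | O[C@@H]1C[C@@H](OCc2ccc(OC)cc2)C(C(=O)OC)(C(=O)OC)C=C1Br | intermediate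
8 | dimethyl (4R,6R)-3-bromo-4-[(tert-butyldimethylsilyl)oxy]-6-[(4-methoxybenzyl)oxy]cyclohex-2-ene-1,1-dicarboxylate | CC(C)(C)[Si](C)(C)O[C@@H]1C[C@@H](OCc2ccc(OC)cc2)C(C(=O)OC)(C(=O)OC)C=C1Br | intermediate
9 | [(4R,6R)-3-bromo-4-[(tert-butyldimethylsilyl)oxy]-6-[(4-methoxybenzyl)oxy]cyclohex-2-ene-1,1-diyl]dimethanol | CC(C)(C)[Si](C)(C)O[C@@H]1C[C@@H](OCc2ccc(OC)cc2)C(CO)(CO)C=C1Br | intermediate
10 | [(4R,6R)-3-bromo-4-[(tert-butyldimethylsilyl)oxy]-6-[(4-methoxybenzyl)oxy]cyclohex-2-ene-1,1-diyl]bis(methylene) dimethanesulfonate | CC(C)(C)[Si](C)(C)O[C@@H]1C[C@@H](OCc2ccc(OC)cc2)C(COS(C)(=O)=O)(COS(C)(=O)=O)C=C1Br | intermediate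
11 | {[(1R,5R)-2-bromo-5-[(4-methoxybenzyl)oxy]-4,4-dimethylcyclohex-2-en-1-yl]oxy}(tert-butyl)dimethylsilane | CC(C)(C)[Si](C)(C)O[C@@H]1C[C@@H](OCc2ccc(OC)cc2)C(C)(C)C=C1Br | intermediate
12 | (1R,5R)-4-bromo-5-[(tert-butyldimethylsilyl)oxy]-2,2-dimethylcyclohex-3-en-1-ol | CC(C)(C)[Si](C)(C)O[C@@H]1C[C@@H](O)C(C)(C)C=C1Br | intermediate
13 | {[(1R,5S)-2,5-dibromo-4,4-dimethylcyclohex-2-en-1-yl]oxy}(tert-butyl)dimethylsilane | CC(C)(C)[Si](C)(C)O[C@@H]1C[C@H](Br)C(C)(C)C=C1Br | intermediate
14 | tributyl(1-ethoxyvinyl)stannane | CCCC[Sn](CCCC)(CCCC)C(=C)OCC | starting material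
15 | {[(1R,5S)-5-bromo-2-(1-ethoxyvinyl)-4,4-dimethylcyclohex-2-en-1-yl]oxy}(tert-butyl)dimethylsilane | CC(C)(C)[Si](C)(C)O[C@@H]1C[C@H](Br)C(C)(C)C=C1C(=C)OCC | intermediate
16 | 1-[(4S,6R)-4-bromo-6-[(tert-butyldimethylsilyl)oxy]-3,3-dimethylcyclohex-1-en-1-yl]-2-chloroethan-1-one | CC(C)(C)[Si](C)(C)O[C@@H]1C[C@H](Br)C(C)(C)C=C1C(=O)CCl | intermediate
17 | (1R)-1-[(4S,6R)-4-bromo-6-[(tert-butyldimethylsilyl)oxy]-3,3-dimethylcyclohex-1-en-1-yl]-2-chloroethan-1-ol | CC(C)(C)[Si](C)(C)O[C@@H]1C[C@H](Br)C(C)(C)C=C1[C@@H](O)CCl | intermediate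
18 | {[(1R,5S)-5-bromo-2-[(1S)-1-bromo-2-chloroethyl]-4,4-dimethylcyclohex-2-en-1-yl]oxy}(tert-butyl)dimethylsilane | CC(C)(C)[Si](C)(C)O[C@@H]1C[C@H](Br)C(C)(C)C=C1[C@H](Br)CCl | intermediate
19 | (1R,5S)-5-bromo-2-[(1S)-1-bromo-2-chloroethyl]-4,4-dimethylcyclohex-2-en-1-ol | O[C@@H]1C[C@H](Br)C(C)(C)C=C1[C@H](Br)CCl | intermediate
20 | (1R,5S)-5-bromo-2-[(1S)-1-bromo-2-chloroethyl]-4,4-dimethylcyclohex-2-en-1-yl acetate | CC(=O)O[C@@H]1C[C@H](Br)C(C)(C)C=C1[C@H](Br)CCl | target

Total step count: 16. Longest linear sequence: 15 steps (steps 1 and 3–16 from pyrone 1; equally steps 2–16 from alcohol 3).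

Steps most likely to fail

Step 3. The chiral copper catalyst may give poor facial selectivity with the brominated pyrone, or fail to turn over while the vinyl ether polymerises. The fallback sets out from 2 and 5 and gives up catalyst control for resolution. The cycloaddition would be run with achiral Yb(OTf)3 in CH2Cl2 at −20 °C, which gives 6 together with its mirror image, the enantiomeric adduct F1. Methanolysis as in step 4 then gives 7 mixed with the antipodal hydroxy diester F2. Lipase-catalysed acylation (Burkholderia cepacia lipase, vinyl acetate, tert-butyl methyl ether, 30 °C), which for 2-halocycloalk-2-en-1-ols normally acylates the (R)-carbinol, should convert 7 into the C1 acetate F3 and leave F2 behind. After separation, K2CO3 in MeOH returns F3 to 7, where the route is rejoined.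

Step 10. Substitution at the neopentyl carbinol C3 is slow, so E2 loss toward C2, methyl migration from C4 or cleavage of the silyl ether by the hot phosphonium reagent may overtake the SN2 event. The fallback sets out from 12 and separates activation from displacement. ClCH2SO2Cl and pyridine in CH2Cl2 at 0 °C would give the isolable C3 chloromethanesulfonate F4, a leaving group more reactive than a mesylate yet not prone to ionise like a triflate. An excess of LiBr in DMF at 50 °C should then displace it with inversion to give 13, where the route is rejoined.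

Step 11. Oxidative addition at the hindered C6–Br bond beside the silyloxy-bearing C1 may be slow, letting protodestannylation of 14 or hydrolysis of the enol ether product win. The fallback sets out from 11, before any alkyl bromide is present, and replaces palladium coupling by an organolithium acylation.
- Bromine–lithium exchange with t-BuLi (2 equiv, THF, −78 °C) and addition to N-methoxy-N-methylacetamide would give the methyl ketone F5.
- DDQ as in step 9 would give the hydroxy enone F6.
- Bromination as in step 10 would give the C3-bromo enone F7.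
- Kinetic enolisation with LiHMDS and TMSCl at −78 °C, possible only at the methyl group, would give the trimethylsilyl enol ether F8, which is not isolated.
- NCS would chlorinate F8 at C8 to give 16, where the route is rejoined.

Further compounds
F1 | step 3 | methyl (1S,4S,5S)-7-bromo-5-[(4-methoxybenzyl)oxy]-3-oxo-2-oxabicyclo[2.2.2]oct-7-ene-4-carboxylate | O=C1O[C@H]2C[C@H](OCc3ccc(OC)cc3)[C@]1(C(=O)OC)C=C2Br
F2 | step 3 | dimethyl (4S,6S)-3-bromo-4-hydroxy-6-[(4-methoxybenzyl)oxy]cyclohex-2-ene-1,1-dicarboxylate | O[C@H]1C[C@H](OCc2ccc(OC)cc2)C(C(=O)OC)(C(=O)OC)C=C1Br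
F3 | step 3 | dimethyl (4R,6R)-4-acetoxy-3-bromo-6-[(4-methoxybenzyl)oxy]cyclohex-2-ene-1,1-dicarboxylate | CC(=O)O[C@@H]1C[C@@H](OCc2ccc(OC)cc2)C(C(=O)OC)(C(=O)OC)C=C1Br
F4 | step 10 | (1R,5R)-4-bromo-5-[(tert-butyldimethylsilyl)oxy]-2,2-dimethylcyclohex-3-en-1-yl chloromethanesulfonate | CC(C)(C)[Si](C)(C)O[C@@H]1C[C@@H](OS(=O)(=O)CCl)C(C)(C)C=C1Br
F5 | step 11 | 1-[(4R,6R)-6-[(tert-butyldimethylsilyl)oxy]-4-[(4-methoxybenzyl)oxy]-3,3-dimethylcyclohex-1-en-1-yl]ethan-1-one | CC(C)(C)[Si](C)(C)O[C@@H]1C[C@@H](OCc2ccc(OC)cc2)C(C)(C)C=C1C(C)=O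
F6 | step 11 | 1-[(4R,6R)-6-[(tert-butyldimethylsilyl)oxy]-4-hydroxy-3,3-dimethylcyclohex-1-en-1-yl]ethan-1-one | CC(C)(C)[Si](C)(C)O[C@@H]1C[C@@H](O)C(C)(C)C=C1C(C)=O
F7 | step 11 | 1-[(4S,6R)-4-bromo-6-[(tert-butyldimethylsilyl)oxy]-3,3-dimethylcyclohex-1-en-1-yl]ethan-1-one | CC(C)(C)[Si](C)(C)O[C@@H]1C[C@H](Br)C(C)(C)C=C1C(C)=O
F8 | step 11 | {[(1R,5S)-5-bromo-4,4-dimethyl-2-{1-[(trimethylsilyl)oxy]vinyl}cyclohex-2-en-1-yl]oxy}(tert-butyl)dimethylsilane | CC(C)(C)[Si](C)(C)O[C@@H]1C[C@H](Br)C(C)(C)C=C1C(=C)O[Si](C)(C)C
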